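Percent columns mislead: J loses 0.0507 h⁻¹ of its charge per hour in Monday's run and 0.0320 h⁻¹ in Tuesday's, as if each run had its own pace. Multiplied by the charges, the two losses nearly coincide, and their mean is the feed 0.0197 M h⁻¹, the J entering solution per hour while solid lasts.

| setting | Monday's | Tuesday's | flask |
|---|---|---|---|
| J | 0.40 M | 0.60 M | 0.80 M |
| X | 200 mM (held) | 200 mM (held) | 200 mM (held) |
| remark | run made earlier | run made earlier |  |
| time |  |  | 25 h |

| run | time / h | L / % | J / % |
|---|---|---|---|
| Monday's | 5.00 | 16 | 74 |
| Monday's | 10.0 | 39 | 50 |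
| Monday's | 15.0 | 53 | 24 |
| Monday's | 20.0 | 64 | 0 |
| Monday's | 25.0 | 54 | 1 |
| Monday's | 30.0 | 46 | 0 |
| Tuesday's | 2.00 | 3 | 95 |
| Tuesday's | 6.00 | 15 | 80 |
| Tuesday's | 10.0 | 22 | 70 |
| Tuesday's | 15.0 | 31 | 50 |
| Tuesday's | 25.0 | 48 | 20 |
| Tuesday's | 30.0 | 54 | 3 |

(readings scatter by 2 percentage points)

* how much L there is at 25 h, in percent of the J charged
* concentration of Z in solution at 25 h, in percent of saturation

- J is a solid; its amount is given per volume of the solution
- at the start none of Z is dissolved
- steps that have been proposed: X <-> Z; G + Z -> L; G -> E; L -> Q; J <-> G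
- at the start none of J is in solution

J is the limiting reagent, since X is held. The flask's solid lasts 40.5 h, longer than 25 h, so the feed holds throughout, at 0.0247 h⁻¹ of the charge.

After Monday's J reads 0%, L falls at a read 0.0330 h⁻¹. Applying that loss to Monday's L readings puts 23.1% in Q by 20.0 h. The share passing through L is therefore 87.1%. The books of this reckoning for the flask at 25 h, in fractions of the charge:

J still undissolved: 38.3%

L, gaining its share of the feed and decaying: 36.6%

Q: 17.2%

E and G: 7.94%

Z is unread; this reckoning assumes X passes into Z quickly, leaving Z close to 200 mM.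

The forecast, following Tuesday's absolute L curve, gives L 36% and Z 77% of saturation, “this figure is poorly determined”, so it stands lower on Z than this reckoning.

The flask gives L 36.5% and Z 97.9% of saturation.

    X ⇌ Z, rate k1*(csat - [Z]) (kL = 4.30 h⁻¹)
    G + Z → L (k = 5.70 M⁻¹ h⁻¹)
    G → E (k = 0.110 h⁻¹)
    L → Q (k = 0.0370 h⁻¹)
    J ⇌ G, rate k5*(cs5 - [G]) while solid is left; crystals form when [G] > cs5 (solubility = 0.280 M, k = 0.0760 h⁻¹)

At 25.0 h the flask holds G at 2.04%, in quasi-steady state, with G made and used in the ratio 1.00, while J stands at 37.3%. The same feed gives a neighbour flask charged with 0.32 M of J a solid lasting 16.2 h, shorter than 25 h. That neighbour flask holds J at 0% at 25.0 h, with L at 50.7%.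

The data are simulated with constants of no real substance; scatter was added.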